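Remark on numbering: ring atoms are numbered as in quinic acid throughout (C1 quaternary carbinol, C3 the caffeoylated carbon, C4 the p-coumaroylated carbon, C5 the free carbinol, C7 the carboxyl carbon); systematic names keep their own locants.

## Analysis of the target

Compound 27 is the 3-O-caffeoyl-4-O-p-coumaroyl ester of (−)-quinic acid, (1R,3R,4S,5R): one cyclohexane ring with a tertiary hydroxyl and a carboxyl at C1, a 3,4-dihydroxycinnamate on O3, a 4-hydroxycinnamate on O4 and a free hydroxyl at C5. All four stereocentres lie on the ring. O1, O3 and O4 are on one face, the carboxyl and O5 on the other, so that C3/C4 are cis and C4/C5 trans. In the preferred chair the carboxyl, O4 and O5 are equatorial and O1 and O3 axial. The sensitive parts are the two (E)-cinnamates on neighbouring oxygens next to a free hydroxyl (acyl migration under base), the catechol (oxidation) and the two alkenes (no hydrogenolysis). The main difficulty is telling four oxygens apart: O3 and O4 carry different acyl groups, O5 and O1 none. A second difficulty is the quaternary C1, whose two CH2 arms differ only at the next atom. The strategy rests on two features. C3 (as a ketone), the oxygen-bearing C4 and the carbinol C5 form an aldol retron across C4–C5. Opening that bond leaves a chain in which C1, with its hydroxyl, carboxyl and two CH2 arms, is an α-alkylated malic acid.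

## Retrosynthetic reasoning

27 to 26. The last step should remove protecting groups only and should not be basic, because base moves acyl groups between O3, O4 and O5. In 26 the three phenols are acetates and C7 is tied to O5 as a bridged lactone. Acid hydrolysis cuts the C7–O5 bond and the three aryl acetate C–O bonds.

26 to 22 and 25, 22 to 21, 21 to 17 and 20. The two cinnamate C–O bonds are cut one at a time. The O4 ester is made last, from alcohol 22 and acid chloride 25. Alcohol 22 comes from 21 by oxidative removal of the 4-methoxybenzyl ether, and 21 from lactone 17 and acid chloride 20. The order follows from how the oxygens arise: O4 is an ether from the start, and O3 is the only free secondary hydroxyl of 17. In the lactone the O3 ester is equatorial and O4 axial, so the first acyl group has no drive to migrate once O4 is unmasked. The acid chlorides 20 and 25 come from the phenolic acids 18 and 23 through the acetates 19 and 24.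

17 to 15. The lactone C7–O5 bond is cut to give methyl ester 15, through acid 16. Only O5 is cis to the carboxyl, so the lactone blocks the acid and O5 together and leaves O3 as the one secondary hydroxyl.

15 to 14. The C3–H bond is cut: 15 comes from ketone 14 by hydride addition from the equatorial side. The reduction is placed before the lactonisation. In the monocyclic chair the axial C1 oxygen shields the axial trajectory at C3, whereas on the bridged lactone a bulky hydride would enter from the wrong face.

14 to 13 (key disconnection). The C4–C5 bond is cut as an aldol, which opens the ring and removes two stereocentres. It leaves ketoaldehyde 13, whose single stereocentre can be bought. The other aldol cut, C1–C2, would need a seven-carbon chain with three stereocentres. A further gain is that the donor carbon C4 carries O4 as an ether, so this oxygen is differentiated before the ring exists. The forward reaction must form the enamine of the C3 ketone toward C4, make C4/C5 trans, and pair this with the fixed C1.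

13 to 12, 11 and 9. Ketoaldehyde 13 is too labile to be carried far, so both carbonyl groups are unmasked late and under neutral conditions. The aldehyde is traced to thioester 12 (C5–H bond, neutral palladium-catalysed reduction), 12 to acid 11 (C–S bond), and the C3 ketone of 11 to the 1,1-disubstituted alkene of 9 (ozonolysis). No alkoxide base is used once the ketone is present, because the β-hydroxy ketone could cleave at C1–C2 by retro-aldol and lose the C1 configuration.

9 to 8, 8 to 3 and 6. Acid 9 is the methanolysis product of dioxolanone 8. That single step frees the tertiary hydroxyl, makes the C7 methyl ester and leaves the other carboxyl as the acid, so the two carboxyls of the C4 acid 1 are distinguished without a selective reduction. The C1–C2 bond is then cut: 8 comes from the enolate 7 of acetal 3 and allylic bromide 6. Bromide 6 delivers C2, C3, C4 and the protected O4 in one piece, with its exo-methylene as the masked C3 carbonyl. Acetal 3 comes from 1 and 2, and 6 from 4 and 5. The stereocentre of 1 is planar in 7 but is remembered by the acetal carbon. The electrophile enters trans to the tert-butyl group, so C1 is rebuilt with retention.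

## Alternatives that were turned down

Alternative 1: The disconnection is the C1–O bond, with the ring and C3, C4 and C5 taken from the chiral-pool acid A3 (shikimic acid). The forward key step is a Sharpless asymmetric epoxidation of the allylic alcohol A2 (C7 reduced to the carbinol, O3/O4 as acetonide, O5 silylated) to the epoxy alcohol A1. Hydride opening at C2 and reoxidation of C7 follow.
- For it: three of the four stereocentres are bought, the fourth is set under reagent control, and no ring has to be built. On stereochemical security at C3–C5 this plan is stronger than the chosen one.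
- Against it: C7 is reduced and reoxidised only to place one hydroxyl. The epoxide oxygen must go to the ring face that already carries the cis-fused acetonide, so the catalyst has to override the substrate. The hydride must open the epoxide at the distal secondary carbon C2, next to the acetonide, whereas hydrides bound to the primary alkoxide prefer the proximal carbon. The acetonide masks O3 and O4 together, so the two oxygens that need different acyl groups still have to be told apart by a selective acylation.
- Comparison: the chosen route accepts one risky ring closure, but O4, O3 and O5 arise as ether, ketone and aldehyde oxygen and so never need to be distinguished afterwards.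

Alternative 2: The disconnection cuts C2–C3 and C1–C6 in a catalytic asymmetric Diels–Alder reaction of the diene A4 (buta-1,3-diene) with the dienophile A5 (2-(benzoyloxy)acrolein) to give A6 ((S)-1-formylcyclohex-3-en-1-yl benzoate). The rest is relayed from C1: oxidation of the aldehyde, halolactonisation onto the alkene, elimination and cis-dihydroxylation from the exo face.
- For it: ring and quaternary centre come in one catalytic step from very simple materials. The relay through the bridged lactone is sterically clear, and it would probably reach the lactone triol in fewer steps than the chosen route needs for 17.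
- Against it: enantioselection at C1 has to be achieved with an unsubstituted, poorly reactive diene, and nothing later can correct it. The cis-3,4-diol comes out of the dihydroxylation undifferentiated, so the two acyl groups must be placed by a modest equatorial/axial reactivity difference in the presence of the tertiary hydroxyl. The tertiary benzoate also has to be removed.
- Comparison: the chosen route buys C1 in full enantiopurity and has O4 protected from the outset.

Alternative 3: The disconnection cuts C5–C6 and C1–C2 in a one-pot enzymatic cascade. A DAHP synthase joins A7 (phosphoenolpyruvate) to A8 (D-erythrose 4-phosphate), and a dehydroquinate synthase closes the ring by intramolecular aldol addition to give A9 (3-dehydroquinic acid).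
- For it: three stereocentres are set with enzymatic fidelity in water in a single operation. It is the shortest way to the carbocycle, and A9 has the oxidation pattern of 14. On stereocontrol and brevity it is stronger than the chosen route.
- Against it: two enzymes must be produced. A8 is unstable and both substrates are costly. The cyclase needs a nicotinamide cofactor and a divalent metal ion. The product is a very polar, unprotected keto triol acid whose C3 reduction has no bias, and whose O3, O4, O5 and carboxyl must all be differentiated afterwards.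
- Comparison: the chosen route delivers the same skeleton as the organic-soluble, O4-protected ester 14 with ordinary reagents.

Key step: step 8

## Route

Step 1
Reactants: 1 (S)-malic acid; 2 pivalaldehyde
Product: 3 [(2S,4S)-2-tert-butyl-5-oxo-1,3-dioxolan-4-yl]acetic acid (cis isomer)
Conditions: 2 (excess), p-TsOH·H2O (cat.), H2SO4 (cat.), pentane, reflux, Dean–Stark; recrystallisation
Reagents that add atoms: none
Why: Acid-catalysed acetalisation with azeotropic removal of water; the α-hydroxy acid unit closes the five-membered dioxolanone in preference to a six-membered ring through the distal carboxyl, and the cis acetal (tert-butyl and CH2CO2H on one face) is the thermodynamic isomer and should crystallise free of the trans one. The acetal carbon is the new stereocentre that carries the chirality through the enolate (self-regeneration of stereocentres).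

Step 2
Reactants: 4 4-methoxybenzyl alcohol; 5 3-bromo-2-(bromomethyl)prop-1-ene
Product: 6 1-({[2-(bromomethyl)prop-2-en-1-yl]oxy}methyl)-4-methoxybenzene
Conditions: NaH, THF, 0 °C; added to 5 (3 equiv), 0 °C → rt
Reagents that add atoms: none
Why: Williamson ether synthesis; the two allylic positions of 5 are equivalent, SN2 and SN2' give the same product, and the excess of 5 suppresses the bis-ether.

Step 3
Reactants: 3 [(2S,4S)-2-tert-butyl-5-oxo-1,3-dioxolan-4-yl]acetic acid; 6 1-({[2-(bromomethyl)prop-2-en-1-yl]oxy}methyl)-4-methoxybenzene
Product: 8 2-[(2S,4S)-2-tert-butyl-4-(2-{[(4-methoxybenzyl)oxy]methyl}prop-2-en-1-yl)-5-oxo-1,3-dioxolan-4-yl]acetic acid, via dilithium enolate carboxylate 7 (not isolated)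
Conditions: LiN(SiMe3)2 (2.2 equiv), THF, −78 °C; then 6, −78 → −30 °C; cold 1 M HCl work-up
Reagents that add atoms: none
Why: Enolate alkylation under the self-regeneration-of-stereocentres principle: two equivalents of base give the carboxylate enolate 7, in which C1 is planar and only the acetal centre remains. The reactive allylic bromide enters trans to the tert-butyl group, on the face from which the proton left, so C1 is formed with retention (4S).

Step 4
Reactants: 8 2-[(2S,4S)-2-tert-butyl-4-(2-{[(4-methoxybenzyl)oxy]methyl}prop-2-en-1-yl)-5-oxo-1,3-dioxolan-4-yl]acetic acid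
Product: 9 (3S)-3-hydroxy-3-(methoxycarbonyl)-5-{[(4-methoxybenzyl)oxy]methyl}hex-5-enoic acid
Conditions: NaOMe (3 equiv), MeOH, 0 °C → rt; then 1 M HCl to pH 3, 0 °C
Reagents that add atoms: sodium methoxide, [Na+].[O-]C
Why: Methoxide attacks the activated acyl carbon of the dioxolanone and the resulting hemiacetal alkoxide releases pivalaldehyde, which leaves the C7 methyl ester and the free tertiary hydroxyl, while the side-chain carboxylate is inert and stays as the acid. The stereocentre is not involved; the step is run before any ketone exists so that no β-hydroxy ketone meets alkoxide.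

Step 5
Reactants: 9 (3S)-3-hydroxy-3-(methoxycarbonyl)-5-{[(4-methoxybenzyl)oxy]methyl}hex-5-enoic acid
Product: 11 (3S)-3-hydroxy-3-(methoxycarbonyl)-6-[(4-methoxybenzyl)oxy]-5-oxohexanoic acid, via secondary ozonide 10 (not isolated)
Conditions: O3, CH2Cl2, −78 °C (Sudan Red 7B end point); then PPh3, −78 °C → rt
Reagents that add atoms: ozone, [O-][O+]=O
Why: Ozonolysis of the 1,1-disubstituted alkene, which reacts much faster than the anisyl ring when the ozone stream is stopped at the indicator end point; PPh3 reduces the ozonide to the C3 ketone and formaldehyde. The medium stays cold and neutral, so the new β-hydroxy ketone should not cleave.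

Step 6
Reactants: 11 (3S)-3-hydroxy-3-(methoxycarbonyl)-6-[(4-methoxybenzyl)oxy]-5-oxohexanoic acid
Product: 12 methyl (2S)-4-(ethylsulfanyl)-2-hydroxy-2-{3-[(4-methoxybenzyl)oxy]-2-oxopropyl}-4-oxobutanoate
Conditions: EtSH (3 equiv), EDC·HCl, DMAP (cat.), CH2Cl2, 0 °C → rt
Reagents that add atoms: ethanethiol, CCS
Why: Carbodiimide thioesterification (Steglich type); the thiol outcompetes the hindered tertiary hydroxyl for the activated acid, and the methyl ester and the ketone are untouched.

Step 7
Reactants: 12 methyl (2S)-4-(ethylsulfanyl)-2-hydroxy-2-{3-[(4-methoxybenzyl)oxy]-2-oxopropyl}-4-oxobutanoate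
Product: 13 methyl (2R)-2-hydroxy-5-[(4-methoxybenzyl)oxy]-4-oxo-2-(2-oxoethyl)pentanoate
Conditions: Et3SiH (3 equiv), 10% Pd/C (5 mol%), acetone, rt; filtered and used crude
Reagents that add atoms: none
Why: Fukuyama reduction: palladium inserts into the C–S bond, silicon delivers hydride and the acyl palladium hydride gives the aldehyde and stops there; ketone, ester and the benzyl-type ether are inert in acetone. The descriptor changes from S to R only because the aldehyde arm now ranks below the ketone arm.

Step 8
Reactants: 13 methyl (2R)-2-hydroxy-5-[(4-methoxybenzyl)oxy]-4-oxo-2-(2-oxoethyl)pentanoate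
Product: 14 methyl (1R,3R,4S)-1,3-dihydroxy-4-[(4-methoxybenzyl)oxy]-5-oxocyclohexane-1-carboxylate (methyl 4-O-(4-methoxybenzyl)-3-dehydroquinate)
Conditions: L-proline (30 mol%), DMSO (0.05 M), 20 °C
Reagents that add atoms: none
Why: Intramolecular enamine aldol of the Hajos–Parrish–Eder–Sauer–Wiechert type, with the donor regiochemistry known from proline aldols of α-oxygenated ketones. L-Proline condenses with the C3 ketone and the enamine forms toward the oxygen-bearing C4; the enamine toward C2 and the enamine of the aldehyde could only close four-membered rings, so they form reversibly and lead nowhere. C4 adds to the C5 aldehyde in a chair-like transition state in which the carboxylic acid of the catalyst is hydrogen-bonded to the aldehyde oxygen, and hydrolysis of the iminium ion returns the catalyst; the C3=C4 enamine bond lies inside the new ring and the C5=O bond outside it, so the closure is 6-(enolendo)-exo-trig. C4 is set by the catalyst: the aldehyde is delivered to the enamine face that carries the carboxylic acid of the L-amino acid, which with the (E)-enamine (O4 trans to nitrogen) gives 4S. C5 is set by the same hydrogen bond: the ring holds C6 gauche to C3 and the aldehyde oxygen must point to the acid, which places O5 antiperiplanar to O4 and gives the trans 4S,5R pair. The pairing with C1 needs no induction from C1, since C1 is fixed beforehand and the hand of the catalyst decides which diastereomer forms; in this transition state the C1 ester is axial and the tertiary hydroxyl equatorial, and the product relaxes by ring inversion to the chair with CO2Me, O4 and O5 all equatorial. The step needs trans C4/C5 and the right pairing with C1: the first is secured by the geometry of the enolendo closure and backed by the easy epimerisation of C4 to the diequatorial ketol, the second by the choice of the L catalyst.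

Step 9
Reactants: 14 methyl (1R,3R,4S)-1,3-dihydroxy-4-[(4-methoxybenzyl)oxy]-5-oxocyclohexane-1-carboxylate
Product: 15 methyl (3R,5R)-1,3,5-trihydroxy-4-[(4-methoxybenzyl)oxy]cyclohexane-1-carboxylate (methyl 4-O-(4-methoxybenzyl)quinate; O1 and O3 and O4 on one face)
Conditions: LiBH(sec-Bu)3 (3.5 equiv), THF, −78 °C; AcOH quench
Reagents that add atoms: none
Why: Reduction by a bulky trialkylborohydride under steric approach control: in the chair of 14 the axial trajectory at C3 is blocked by the axial C1 oxygen and by H5, so hydride enters equatorially and the new hydroxyl is axial, cis to O1 and O4 (3R). At −78 °C the C5 alkoxide should not open the ring by retro-aldol and the ester is not reduced.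

Step 10
Reactants: 15 methyl (3R,5R)-1,3,5-trihydroxy-4-[(4-methoxybenzyl)oxy]cyclohexane-1-carboxylate
Product: 17 (1S,3R,4R,5R)-1,3-dihydroxy-4-[(4-methoxybenzyl)oxy]-6-oxabicyclo[3.2.1]octan-7-one, via 4-O-(4-methoxybenzyl)quinic acid 16 (not isolated)
Conditions: LiOH·H2O, THF/H2O, 0 °C; 1 M HCl to pH 3, extraction; then EDC·HCl, DMAP (cat.), CH2Cl2/DMF (0.01 M), rt
Reagents that add atoms: lithium hydroxide monohydrate, [Li+].[OH-].O
Why: Saponification of the activated α-hydroxy ester, then carbodiimide lactonisation at high dilution; only O5 is cis to the carboxyl, so after ring inversion it alone can reach the activated acid and the γ-lactone closes across C1 and C5. No stereocentre is touched and O3 is left as the only secondary hydroxyl.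

Step 11
Reactants: 18 caffeic acid
Product: 19 (2E)-3-(3,4-diacetoxyphenyl)prop-2-enoic acid
Conditions: Ac2O (3 equiv), pyridine, DMAP (cat.), rt; aqueous HCl work-up
Reagents that add atoms: acetic anhydride, CC(=O)OC(C)=O
Why: Acetylation of both phenols; the mixed anhydride at the carboxyl is hydrolysed in the aqueous work-up. The acetates make the catechol inert to the quinone oxidant of step 14.

Step 12
Reactants: 19 (2E)-3-(3,4-diacetoxyphenyl)prop-2-enoic acid
Product: 20 (2E)-3-(3,4-diacetoxyphenyl)prop-2-enoyl chloride
Conditions: (COCl)2 (1.5 equiv), DMF (cat.), CH2Cl2, 0 °C → rt; evaporation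
Reagents that add atoms: oxalyl chloride, O=C(Cl)C(=O)Cl
Why: Acid chloride formation through the chloroiminium salt from DMF; the aryl acetates and the E alkene are stable to it.

Step 13
Reactants: 17 (1S,3R,4R,5R)-1,3-dihydroxy-4-[(4-methoxybenzyl)oxy]-6-oxabicyclo[3.2.1]octan-7-one; 20 (2E)-3-(3,4-diacetoxyphenyl)prop-2-enoyl chloride
Product: 21 (1R,3R,4R,5R)-1-hydroxy-4-[(4-methoxybenzyl)oxy]-7-oxo-6-oxabicyclo[3.2.1]octan-3-yl (2E)-3-(3,4-diacetoxyphenyl)prop-2-enoate
Conditions: 20 (1.2 equiv), pyridine (3 equiv), DMAP (0.1 equiv), CH2Cl2, 0 °C → rt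
Reagents that add atoms: none
Why: DMAP-catalysed acylation; the equatorial secondary O3 hydroxyl is far more reactive than the tertiary bridgehead hydroxyl at C1, which is hindered and deactivated by the lactone carbonyl.

Step 14
Reactants: 21 (1R,3R,4R,5R)-1-hydroxy-4-[(4-methoxybenzyl)oxy]-7-oxo-6-oxabicyclo[3.2.1]octan-3-yl (2E)-3-(3,4-diacetoxyphenyl)prop-2-enoate
Product: 22 (1R,3R,4R,5R)-1,4-dihydroxy-7-oxo-6-oxabicyclo[3.2.1]octan-3-yl (2E)-3-(3,4-diacetoxyphenyl)prop-2-enoate
Conditions: DDQ (1.5 equiv), CH2Cl2/pH 7 phosphate buffer (10:1), 0 °C → rt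
Reagents that add atoms: none
Why: Oxidative cleavage of the 4-methoxybenzyl ether by hydride abstraction and hydrolysis of the oxocarbenium ion; the acetylated cinnamate rings are too electron-poor to react. On the bridged lactone the O3 ester is equatorial and the freed O4 hydroxyl axial, so migration of the acyl group to O4 is uphill.

Step 15
Reactants: 23 p-coumaric acid
Product: 24 (2E)-3-(4-acetoxyphenyl)prop-2-enoic acid
Conditions: Ac2O (2 equiv), pyridine, DMAP (cat.), rt; aqueous HCl work-up
Reagents that add atoms: acetic anhydride, CC(=O)OC(C)=O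
Why: Acetylation of the phenol as in step 11, so that the acid chloride can be formed and the phenol does not compete in the esterification.

Step 16
Reactants: 24 (2E)-3-(4-acetoxyphenyl)prop-2-enoic acid
Product: 25 (2E)-3-(4-acetoxyphenyl)prop-2-enoyl chloride
Conditions: (COCl)2 (1.5 equiv), DMF (cat.), CH2Cl2, 0 °C → rt; evaporation
Reagents that add atoms: oxalyl chloride, O=C(Cl)C(=O)Cl
Why: Acid chloride formation as in step 12.

Step 17
Reactants: 22 (1R,3R,4R,5R)-1,4-dihydroxy-7-oxo-6-oxabicyclo[3.2.1]octan-3-yl (2E)-3-(3,4-diacetoxyphenyl)prop-2-enoate; 25 (2E)-3-(4-acetoxyphenyl)prop-2-enoyl chloride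
Product: 26 (1R,3R,4R,5R)-3-{[(2E)-3-(3,4-diacetoxyphenyl)prop-2-enoyl]oxy}-1-hydroxy-7-oxo-6-oxabicyclo[3.2.1]octan-4-yl (2E)-3-(4-acetoxyphenyl)prop-2-enoate
Conditions: 25 (2 equiv), pyridine, DMAP (0.3 equiv), CH2Cl2, rt → 35 °C
Reagents that add atoms: none
Why: DMAP-catalysed acylation of the axial secondary O4 hydroxyl with an excess of acid chloride; the tertiary C1 hydroxyl is slower still, and the O3 ester has no thermodynamic reason to move.

Step 18
Reactants: 26 (1R,3R,4R,5R)-3-{[(2E)-3-(3,4-diacetoxyphenyl)prop-2-enoyl]oxy}-1-hydroxy-7-oxo-6-oxabicyclo[3.2.1]octan-4-yl (2E)-3-(4-acetoxyphenyl)prop-2-enoate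
Product: 27 (1R,3R,4S,5R)-3-{[(2E)-3-(3,4-dihydroxyphenyl)prop-2-enoyl]oxy}-1,5-dihydroxy-4-{[(2E)-3-(4-hydroxyphenyl)prop-2-enoyl]oxy}cyclohexane-1-carboxylic acid (CNP0077575.1)
Conditions: 2 M aqueous HCl/THF (1:3), rt → 35 °C; reversed-phase chromatography
Reagents that add atoms: water, O
Why: Acid hydrolysis: aryl acetates and the strained γ-lactone hydrolyse faster than the conjugated secondary cinnamates, and acid does not promote acyl migration to the freed O5 hydroxyl. In water the equilibrium lies on the side of the open hydroxy acid, which returns to the chair with the carboxyl equatorial.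

## Compound list

1 | (S)-malic acid, (2S)-2-hydroxybutanedioic acid | O[C@H](C(=O)O)CC(=O)O | starting material
2 | pivalaldehyde (2,2-dimethylpropanal) | CC(C)(C)C=O | starting material
3 | [(2S,4S)-2-tert-butyl-5-oxo-1,3-dioxolan-4-yl]acetic acid, cis | OC(=O)C[C@@H]1O[C@H](C(C)(C)C)OC1=O | intermediate
4 | 4-methoxybenzyl alcohol | COc1ccc(CO)cc1 | starting material
5 | 3-bromo-2-(bromomethyl)prop-1-ene | C=C(CBr)CBr | starting material
6 | 1-({[2-(bromomethyl)prop-2-en-1-yl]oxy}methyl)-4-methoxybenzene | C=C(CBr)COCc1ccc(OC)cc1 | intermediate
7 | dilithium enolate carboxylate of 3, (2S) acetal centre | [Li+].[Li+].[O-]C(=O)CC1=C([O-])O[C@@H](C(C)(C)C)O1 | intermediate (not isolated)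
8 | 2-[(2S,4S)-2-tert-butyl-4-(2-{[(4-methoxybenzyl)oxy]methyl}prop-2-en-1-yl)-5-oxo-1,3-dioxolan-4-yl]acetic acid | OC(=O)C[C@]1(CC(=C)COCc2ccc(OC)cc2)O[C@H](C(C)(C)C)OC1=O | intermediate
9 | (3S)-3-hydroxy-3-(methoxycarbonyl)-5-{[(4-methoxybenzyl)oxy]methyl}hex-5-enoic acid | OC(=O)C[C@](C(=O)OC)(CC(=C)COCc1ccc(OC)cc1)O | intermediate
10 | secondary ozonide (1,2,4-trioxolane) of 9, both configurations at the new ring carbon | OC(=O)C[C@](C(=O)OC)(CC1(COCc2ccc(OC)cc2)OCOO1)O | intermediate (not isolated)
11 | (3S)-3-hydroxy-3-(methoxycarbonyl)-6-[(4-methoxybenzyl)oxy]-5-oxohexanoic acid | OC(=O)C[C@](C(=O)OC)(CC(=O)COCc1ccc(OC)cc1)O | intermediate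
12 | methyl (2S)-4-(ethylsulfanyl)-2-hydroxy-2-{3-[(4-methoxybenzyl)oxy]-2-oxopropyl}-4-oxobutanoate | CCSC(=O)C[C@](C(=O)OC)(CC(=O)COCc1ccc(OC)cc1)O | intermediate
13 | methyl (2R)-2-hydroxy-5-[(4-methoxybenzyl)oxy]-4-oxo-2-(2-oxoethyl)pentanoate | O=CC[C@](O)(C(=O)OC)CC(=O)COCc1ccc(OC)cc1 | intermediate
14 | methyl (1R,3R,4S)-1,3-dihydroxy-4-[(4-methoxybenzyl)oxy]-5-oxocyclohexane-1-carboxylate (methyl 4-O-(4-methoxybenzyl)-3-dehydroquinate) | COc1ccc(CO[C@H]2[C@H](O)C[C@](O)(C(=O)OC)CC2=O)cc1 | intermediate
15 | methyl (3R,5R)-1,3,5-trihydroxy-4-[(4-methoxybenzyl)oxy]cyclohexane-1-carboxylate (methyl 4-O-(4-methoxybenzyl)quinate; O1, O3, O4 on one face, O5 and CO2Me on the other) | COc1ccc(CO[C@H]2[C@H](O)C[C@](O)(C(=O)OC)C[C@H]2O)cc1 | intermediate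
16 | (3R,5R)-1,3,5-trihydroxy-4-[(4-methoxybenzyl)oxy]cyclohexane-1-carboxylic acid (4-O-(4-methoxybenzyl)quinic acid, same faces as 15) | COc1ccc(CO[C@H]2[C@H](O)C[C@](O)(C(=O)O)C[C@H]2O)cc1 | intermediate (not isolated)
17 | (1S,3R,4R,5R)-1,3-dihydroxy-4-[(4-methoxybenzyl)oxy]-6-oxabicyclo[3.2.1]octan-7-one | COc1ccc(CO[C@H]2[C@H]3C[C@](O)(C(=O)O3)C[C@H]2O)cc1 | intermediate
18 | caffeic acid, (2E)-3-(3,4-dihydroxyphenyl)prop-2-enoic acid | OC(=O)/C=C/c1ccc(O)c(O)c1 | starting material
19 | (2E)-3-(3,4-diacetoxyphenyl)prop-2-enoic acid | CC(=O)Oc1ccc(/C=C/C(=O)O)cc1OC(C)=O | intermediate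
20 | (2E)-3-(3,4-diacetoxyphenyl)prop-2-enoyl chloride | CC(=O)Oc1ccc(/C=C/C(=O)Cl)cc1OC(C)=O | intermediate
21 | (1R,3R,4R,5R)-1-hydroxy-4-[(4-methoxybenzyl)oxy]-7-oxo-6-oxabicyclo[3.2.1]octan-3-yl (2E)-3-(3,4-diacetoxyphenyl)prop-2-enoate | COc1ccc(CO[C@H]2[C@H]3C[C@](O)(C(=O)O3)C[C@H]2OC(=O)/C=C/c2ccc(OC(C)=O)c(OC(C)=O)c2)cc1 | intermediate
22 | (1R,3R,4R,5R)-1,4-dihydroxy-7-oxo-6-oxabicyclo[3.2.1]octan-3-yl (2E)-3-(3,4-diacetoxyphenyl)prop-2-enoate | O[C@H]1[C@H]2C[C@](O)(C(=O)O2)C[C@H]1OC(=O)/C=C/c1ccc(OC(C)=O)c(OC(C)=O)c1 | intermediate
23 | p-coumaric acid, (2E)-3-(4-hydroxyphenyl)prop-2-enoic acid | OC(=O)/C=C/c1ccc(O)cc1 | starting material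
24 | (2E)-3-(4-acetoxyphenyl)prop-2-enoic acid | CC(=O)Oc1ccc(/C=C/C(=O)O)cc1 | intermediate
25 | (2E)-3-(4-acetoxyphenyl)prop-2-enoyl chloride | CC(=O)Oc1ccc(/C=C/C(=O)Cl)cc1 | intermediate
26 | (1R,3R,4R,5R)-3-{[(2E)-3-(3,4-diacetoxyphenyl)prop-2-enoyl]oxy}-1-hydroxy-7-oxo-6-oxabicyclo[3.2.1]octan-4-yl (2E)-3-(4-acetoxyphenyl)prop-2-enoate | CC(=O)Oc1ccc(/C=C/C(=O)O[C@H]2[C@H]3C[C@](O)(C(=O)O3)C[C@H]2OC(=O)/C=C/c2ccc(OC(C)=O)c(OC(C)=O)c2)cc1 | intermediate
27 | (1R,3R,4S,5R)-3-{[(2E)-3-(3,4-dihydroxyphenyl)prop-2-enoyl]oxy}-1,5-dihydroxy-4-{[(2E)-3-(4-hydroxyphenyl)prop-2-enoyl]oxy}cyclohexane-1-carboxylic acid (CNP0077575.1) | O=C(/C=C/c1ccc(O)cc1)O[C@H]1[C@H](O)C[C@](O)(C(=O)O)C[C@H]1OC(=O)/C=C/c1ccc(O)c(O)c1 | target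

## Step count and least certain steps

Total step count: 18. Longest linear sequence: 13 steps (1, 3 to 10, 13, 14, 17, 18), from 1 to 27.

Step 8 (key step). The most likely failure is poor diastereofacial control in the pairing with C1. The catalyst-controlled transition state must carry the C1 ester axially, close to the carboxylic acid bound to the aldehyde oxygen. The free tertiary hydroxyl can also activate the aldehyde through an internal hydrogen bond in transition states that use the other enamine face. Further losses can come from dehydration at C1 through the aldehyde enamine and from retro-aldol cleavage of C1–C2, which would also erode the C1 configuration. The fallback changes the substrate so that the C1 oxygen can neither donate a hydrogen bond nor leave. It sets out from 12 and comes back at 14. Silylation of the tertiary hydroxyl (Et3SiOSO2CF3, 2,6-lutidine, CH2Cl2, −78 °C) gives methyl (2S)-4-(ethylsulfanyl)-2-{3-[(4-methoxybenzyl)oxy]-2-oxopropyl}-4-oxo-2-[(triethylsilyl)oxy]butanoate F1. The Fukuyama reduction of step 7 gives the silylated ketoaldehyde methyl (2R)-5-[(4-methoxybenzyl)oxy]-4-oxo-2-(2-oxoethyl)-2-[(triethylsilyl)oxy]pentanoate F2. The L-proline cyclisation then runs with the bulky silyloxy group forced equatorial and should give methyl (1R,3R,4S)-3-hydroxy-4-[(4-methoxybenzyl)oxy]-5-oxo-1-[(triethylsilyl)oxy]cyclohexane-1-carboxylate F3. HF·pyridine in THF removes the silyl group and returns 14.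

Step 9. What may go wrong is loss of facial selectivity (hydride entering axially as well) or retro-aldol ring opening of the C5 alkoxide before reduction.

Step 10. What may go wrong is oligoester formation or rearrangement of the activated acid to the N-acylurea, because ring closure has to wait for ring inversion to the chair with three axial substituents. The fallback avoids carboxyl activation altogether. It sets out from 15 and comes back at 17 by neutral tin-templated transesterification of the methyl ester (Bu2SnO, cat., toluene, reflux, methanol removed over 4 Å sieves). No new compound is made.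

Step 17. What may go wrong is slow acylation of the hindered axial O4 hydroxyl, so that acylation of the tertiary C1 hydroxyl or base-induced acyl migration starts to compete. The fallback blocks O1 so that forcing conditions can be used. It sets out from 21 and comes back at 26. ClCO2CH2CCl3, pyridine and DMAP give the 1-O-(2,2,2-trichloroethoxycarbonyl) derivative of 21 F4. DDQ as in step 14 gives the 1-O-(2,2,2-trichloroethoxycarbonyl) derivative of 22 F5. Acylation with 25 (excess, DMAP, 40 °C) gives the 1-O-(2,2,2-trichloroethoxycarbonyl) derivative of 26 F6. Zn dust in AcOH/THF removes the carbonate and returns 26.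

Step 18. What may go wrong is incomplete or unselective hydrolysis. Lactone opening and removal of three acetates are slow at the acidity that the cinnamates tolerate, and long exposure invites cinnamate cleavage or acyl migration. The fallback separates the two tasks. It sets out from 26 and comes back at 27. Hydrazinium acetate in DMF at 0 °C cleaves only the aryl acetates and gives the triphenolic lactone (1R,3R,4R,5R)-3-{[(2E)-3-(3,4-dihydroxyphenyl)prop-2-enoyl]oxy}-1-hydroxy-7-oxo-6-oxabicyclo[3.2.1]octan-4-yl (2E)-3-(4-hydroxyphenyl)prop-2-enoate F7. A short treatment with dilute aqueous HCl in THF then has only the lactone to open and gives 27.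

## Further compounds

F1 | step 8 | methyl (2S)-4-(ethylsulfanyl)-2-{3-[(4-methoxybenzyl)oxy]-2-oxopropyl}-4-oxo-2-[(triethylsilyl)oxy]butanoate | CCSC(=O)C[C@](C(=O)OC)(CC(=O)COCc1ccc(OC)cc1)O[Si](CC)(CC)CC
F2 | step 8 | methyl (2R)-5-[(4-methoxybenzyl)oxy]-4-oxo-2-(2-oxoethyl)-2-[(triethylsilyl)oxy]pentanoate | O=CC[C@](O[Si](CC)(CC)CC)(C(=O)OC)CC(=O)COCc1ccc(OC)cc1
F3 | step 8 | methyl (1R,3R,4S)-3-hydroxy-4-[(4-methoxybenzyl)oxy]-5-oxo-1-[(triethylsilyl)oxy]cyclohexane-1-carboxylate | COc1ccc(CO[C@H]2[C@H](O)C[C@](O[Si](CC)(CC)CC)(C(=O)OC)CC2=O)cc1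
F0 | step 10 | none | none
F4 | step 17 | 1-O-(2,2,2-trichloroethoxycarbonyl) derivative of 21 | COc1ccc(CO[C@H]2[C@H]3C[C@](OC(=O)OCC(Cl)(Cl)Cl)(C(=O)O3)C[C@H]2OC(=O)/C=C/c2ccc(OC(C)=O)c(OC(C)=O)c2)cc1
F5 | step 17 | 1-O-(2,2,2-trichloroethoxycarbonyl) derivative of 22 | O[C@H]1[C@H]2C[C@](OC(=O)OCC(Cl)(Cl)Cl)(C(=O)O2)C[C@H]1OC(=O)/C=C/c1ccc(OC(C)=O)c(OC(C)=O)c1
F6 | step 17 | 1-O-(2,2,2-trichloroethoxycarbonyl) derivative of 26 | CC(=O)Oc1ccc(/C=C/C(=O)O[C@H]2[C@H]3C[C@](OC(=O)OCC(Cl)(Cl)Cl)(C(=O)O3)C[C@H]2OC(=O)/C=C/c2ccc(OC(C)=O)c(OC(C)=O)c2)cc1
F7 | step 18 | (1R,3R,4R,5R)-3-{[(2E)-3-(3,4-dihydroxyphenyl)prop-2-enoyl]oxy}-1-hydroxy-7-oxo-6-oxabicyclo[3.2.1]octan-4-yl (2E)-3-(4-hydroxyphenyl)prop-2-enoate | O=C(/C=C/c1ccc(O)cc1)O[C@H]1[C@H]2C[C@](O)(C(=O)O2)C[C@H]1OC(=O)/C=C/c1ccc(O)c(O)c1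
A1 | alternative 1 | 1,2-anhydro-5-O-(tert-butyldimethylsilyl)-3,4-O-isopropylidene quinyl alcohol | CC1(C)O[C@H]2[C@H](O[Si](C)(C)C(C)(C)C)C[C@@]3(CO)O[C@H]3[C@H]2O1
A2 | alternative 1 | 5-O-(tert-butyldimethylsilyl)-3,4-O-isopropylidene shikimyl alcohol | CC1(C)O[C@H]2[C@H](O[Si](C)(C)C(C)(C)C)CC(CO)=C[C@H]2O1
A3 | alternative 1 | shikimic acid | O[C@H]1[C@H](O)CC(C(=O)O)=C[C@H]1O
A4 | alternative 2 | buta-1,3-diene | C=CC=C
A5 | alternative 2 | 2-(benzoyloxy)acrolein | C=C(C=O)OC(=O)c1ccccc1
A6 | alternative 2 | (S)-1-formylcyclohex-3-en-1-yl benzoate | C1=CC[C@](OC(=O)c2ccccc2)(C=O)CC1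
A7 | alternative 3 | phosphoenolpyruvate (free acid) | C=C(OP(=O)(O)O)C(=O)O
A8 | alternative 3 | D-erythrose 4-phosphate | O=C[C@H](O)[C@H](O)COP(=O)(O)O
A9 | alternative 3 | 3-dehydroquinic acid | O[C@H]1[C@H](O)C[C@](O)(C(=O)O)CC1=O
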